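In labdane numbering (C10 bears CH3, C8 the formyl carbon C17), the C4(CH2OH)2 carbon of ring A is read as a reduced malonate. Ring-fusion C5 then becomes the β-carbon of an alkylidene Meldrum's acid, and C6 of ring B the γ-carbon of the C8 enal. The route rests on joining these two carbons: an acyclic enal-aldehyde carrying the C9 and C10 stereocentres condenses with Meldrum's acid at its neopentyl aldehyde, and the dienamine of the 2-ethylidene aldehyde attacks the new acceptor through C6. One operation forms C4=C5, then the C5–C6 bond that closes ring B, and sets C5; the malonate carbon afterwards alkylates the C3 chloride to close ring A.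

Key step: step 8

Remark: atom labels C1–C20 follow labdane numbering of the target (C4 carries the two CH2OH groups, C9 the side chain C11–C16); the target is (5S,8S,9R,10S), an ent-labdane with a trans ring fusion and an equatorial formyl group.

Step 1
Reactants: 1 5,6-dihydro-2H-pyran-2-one; 2 potassium vinyltrifluoroborate
Product: 3 (R)-4-vinyltetrahydro-2H-pyran-2-one
Conditions: [Rh(cod)2]BF4 (3 mol%), (R)-BINAP (3.3 mol%), toluene/H2O, 100 °C
Reagents that add atoms: none
Why: Hayashi–Miyaura rhodium-catalysed asymmetric 1,4-addition of an alkenylboron reagent to the unsaturated lactone; by analogy with aryl additions to this lactone the (R)-BINAP complex should deliver vinyl to the face that gives the (R)-centre, which becomes C9.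

Step 2
Reactants: 3 (R)-4-vinyltetrahydro-2H-pyran-2-one
Product: 4 (3S,4S)-3-methyl-4-vinyltetrahydro-2H-pyran-2-one
Conditions: LiN(iPr)2, THF, −78 °C; then MeI, −78 to −40 °C
Reagents that add atoms: iodomethane, CI
Why: lactone enolate alkylation (SN2), in which methyl should enter mainly anti to the C4 vinyl group; any cis epimer is carried on because C3 is re-enolised in step 3.

Step 3
Reactants: 4 (3S,4S)-3-methyl-4-vinyltetrahydro-2H-pyran-2-one; 5 1-chloro-3-iodopropane
Product: 6 (3S,4S)-3-(3-chloropropyl)-3-methyl-4-vinyltetrahydro-2H-pyran-2-one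
Conditions: LiN(iPr)2, THF/DMPU, −78 °C; then 5, −78 to −20 °C
Reagents that add atoms: none
Why: second lactone enolate alkylation (SN2 at the C–I end, chloride untouched); the C4 vinyl group is pseudoaxial next to the methyl-bearing enolate carbon (A1,2 strain), so the electrophile should add anti to it and set the quaternary centre (future C10) with chloropropyl trans and methyl cis to vinyl.

Step 4
Reactants: 6 (3S,4S)-3-(3-chloropropyl)-3-methyl-4-vinyltetrahydro-2H-pyran-2-one
Product: 7 (2S,3S)-2-(3-chloropropyl)-2-methyl-3-vinylpentane-1,5-diol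
Conditions: LiAlH4, THF, 0 °C
Reagents that add atoms: none
Why: hydride reduction of the lactone to the 1,5-diol; the primary chloride and the alkene should be inert at 0 °C.

Step 5
Reactants: 7 (2S,3S)-2-(3-chloropropyl)-2-methyl-3-vinylpentane-1,5-diol
Product: 8 (2S,3S)-2-(3-chloropropyl)-2-methyl-3-vinylpentanedial
Conditions: (COCl)2, DMSO, CH2Cl2, −78 °C; then Et3N, −78 to 0 °C
Reagents that add atoms: none
Why: Swern oxidation, in which both hydroxyls are activated as alkoxysulfonium ions before base is added, so no hydroxy aldehyde is present to lactolise and over-oxidise to a lactone.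

Step 6
Reactants: 8 (2S,3S)-2-(3-chloropropyl)-2-methyl-3-vinylpentanedial
Product: 9 (2S,3R)-2-(3-chloropropyl)-2-methyl-5-(trimethylsilyloxy)-3-vinylpent-4-enal (E/Z mixture)
Conditions: TMSOTf (1.05 equiv), Et3N, CH2Cl2, −20 to 0 °C
Reagents that add atoms: trimethylsilyl trifluoromethanesulfonate, C[Si](C)(C)OS(=O)(=O)C(F)(F)F
Why: soft enolisation and O-silylation (enol silane formation); only the C17 aldehyde has α-hydrogens, so the neopentyl C5 aldehyde cannot react.

Step 7
Reactants: 9 (2S,3R)-2-(3-chloropropyl)-2-methyl-5-(trimethylsilyloxy)-3-vinylpent-4-enal; 10 1,1-dimethoxyethane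
Product: 12 (2S,3S,4E)-2-(3-chloropropyl)-4-ethylidene-2-methyl-3-vinylpentanedial, via β-methoxy aldehyde 11 (not isolated)
Conditions: TMSOTf (10 mol%), CH2Cl2, −78 °C; then DBU, −78 °C to rt
Reagents that add atoms: none
Why: Mukaiyama-type addition of the enol silane to the oxocarbenium ion from the acetal (acetals are activated in preference to aldehydes under silyl triflate catalysis), followed by E1cB loss of methanol; the alkene geometry is of no consequence for step 8.

Step 8
Reactants: 12 (2S,3S,4E)-2-(3-chloropropyl)-4-ethylidene-2-methyl-3-vinylpentanedial; 13 Meldrum's acid (2,2-dimethyl-1,3-dioxane-4,6-dione)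
Product: 15 5-[(1R,5S,6R)-6-(3-chloropropyl)-4-formyl-6-methyl-5-vinylcyclohex-3-en-1-yl]-2,2-dimethyl-1,3-dioxane-4,6-dione, via alkylidene Meldrum's acid 14 (not isolated)
Conditions: ethylenediammonium diacetate (20 mol%), MeCN, rt (condensation), then 50 °C (ring closure)
Reagents that add atoms: none
Why: The primary ammonium acetate first catalyses Knoevenagel condensation of Meldrum's acid with the non-enolisable neopentyl aldehyde of 12 to give 14, and then converts the 2-ethylidene aldehyde into its linear dienamine, whose terminal carbon C6 adds to C5 of the alkylidene Meldrum's acid; hydrolysis of the unsaturated iminium ion returns the catalyst and leaves the C7=C8 enal. The closest known reaction types are domino Knoevenagel sequences of aldehydes carrying a tethered π-nucleophile and the amine-catalysed γ-selective (vinylogous) Michael addition of α-branched enals through dienamines. Ring B is closed in a 6-(enolendo)-exo-trig mode. The new C5 stereocentre is set by the C9 and C10 centres: a chair-like transition state with the vinyl and chloropropyl groups equatorial and the C10 methyl axial, combined with the acceptor rotamer that places the small methyl group next to the Meldrum's carbonyl (least A1,3 strain), exposes the C5 face that leaves H-5 anti to the C10 methyl group. The step needs site selectivity (condensation at the saturated aldehyde, not at the enal) and γ- over α-selectivity: the hindered, conjugated α-branched enal is the less electrophilic carbonyl and is partly held as dienamine, condensation at it is reversible while ring closure is not, and α-attack would have to form a cyclobutane.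

Step 9
Reactants: 15 5-[(1R,5S,6R)-6-(3-chloropropyl)-4-formyl-6-methyl-5-vinylcyclohex-3-en-1-yl]-2,2-dimethyl-1,3-dioxane-4,6-dione
Product: 16 spiro-Meldrum's acid trans-decalin enal (C4 spiro-fused to the dioxanedione, C7=C8 with CHO on C8, vinyl on C9, CH3 on C10, H-5 anti to CH3-10)
Conditions: K2CO3, DMF, 70 °C
Reagents that add atoms: none
Why: intramolecular C-alkylation of the Meldrum's acid anion by the primary chloride (SN2, 6-exo-tet) closes ring A and makes C4 quaternary; the trans ring fusion follows from the C5 and C10 configurations already in place.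

Step 10
Reactants: 16 spiro-Meldrum's acid trans-decalin enal
Product: 18 saturated (8S)-aldehyde (as 16 with C7–C8 single bond, CHO equatorial and trans to the C9 vinyl group), via C8-epimeric aldehyde 17 (not isolated)
Conditions: [(Ph3P)CuH]6, H2O (2 equiv), toluene, rt; then DBU (20 mol%), CH2Cl2, rt
Reagents that add atoms: none
Why: copper hydride conjugate reduction of the enal leaves the vinyl group and the acylal untouched; enolate protonation may give both C8 epimers, and base equilibration through the enol should place the formyl group equatorial, away from the axial C10 methyl group, which is the C8 configuration of the target.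

Step 11
Reactants: 18 saturated (8S)-aldehyde
Product: 19 1,3-dioxolane acetal of 18
Conditions: 1,2-bis(trimethylsilyloxy)ethane, TMSOTf (5 mol%), CH2Cl2, −78 to −20 °C
Reagents that add atoms: 1,2-bis(trimethylsilyloxy)ethane, C[Si](C)(C)OCCO[Si](C)(C)C
Why: silyl-triflate-catalysed acetalisation under aprotic conditions protects the aldehyde without alcoholysis of the Meldrum's acid ring.

Step 12
Reactants: 19 1,3-dioxolane acetal of 18
Product: 20 4,4-bis(hydroxymethyl) trans-decalin with the dioxolane on C8 and vinyl on C9
Conditions: LiAlH4, THF, 0 °C to rt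
Reagents that add atoms: none
Why: hydride reduction of both acyl groups of the 5,5-disubstituted Meldrum's acid gives the 2,2-disubstituted propane-1,3-diol; acetal and alkene are inert.

Step 13
Reactants: 20 4,4-bis(hydroxymethyl) trans-decalin with the dioxolane on C8 and vinyl on C9; 21 3-bromofuran-2(5H)-one
Product: 23 dioxolane-protected target (furan-2(5H)-one attached through its C3 to C12), via B-alkyl-9-BBN borane 22 (not isolated)
Conditions: 9-BBN (excess), THF, rt; then 21, PdCl2(dppf) (5 mol%), AsPh3, Cs2CO3, DMF/H2O, rt
Reagents that add atoms: none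
Why: anti-Markovnikov hydroboration of the terminal vinyl group, then B-alkyl Suzuki–Miyaura coupling with the α-bromo enoate unit of 21, forms the C12–C13 bond; the hydroxyls are tolerated as transient borinates that the aqueous base cleaves.

Step 14
Reactants: 23 dioxolane-protected target
Product: 24 3-{2-[(1R,2S,4aS,8aS)-2-formyl-5,5-bis(hydroxymethyl)-8a-methyldecahydronaphthalen-1-yl]ethyl}furan-2(5H)-one (target)
Conditions: 1 M HCl, THF, rt
Reagents that add atoms: water, O
Why: acid-catalysed acetal hydrolysis; C8 remains in its thermodynamically preferred equatorial configuration and the butenolide is stable to dilute acid.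

Compound list
1 | 5,6-dihydro-2H-pyran-2-one | O=C1C=CCCO1 | starting material
2 | potassium vinyltrifluoroborate | [K+].C=C[B-](F)(F)F | starting material
3 | (R)-4-vinyltetrahydro-2H-pyran-2-one | O=C1C[C@H](C=C)CCO1 | intermediate
4 | (3S,4S)-3-methyl-4-vinyltetrahydro-2H-pyran-2-one (trans) | O=C1[C@@H](C)[C@H](C=C)CCO1 | intermediate
5 | 1-chloro-3-iodopropane | ClCCCI | starting material
6 | (3S,4S)-3-(3-chloropropyl)-3-methyl-4-vinyltetrahydro-2H-pyran-2-one | O=C1[C@@](C)(CCCCl)[C@H](C=C)CCO1 | intermediate
7 | (2S,3S)-2-(3-chloropropyl)-2-methyl-3-vinylpentane-1,5-diol | OC[C@@](C)(CCCCl)[C@H](C=C)CCO | intermediate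
8 | (2S,3S)-2-(3-chloropropyl)-2-methyl-3-vinylpentanedial | O=C[C@@](C)(CCCCl)[C@H](C=C)CC=O | intermediate
9 | (2S,3R)-2-(3-chloropropyl)-2-methyl-5-(trimethylsilyloxy)-3-vinylpent-4-enal (E/Z mixture) | O=C[C@@](C)(CCCCl)[C@H](C=C)C=CO[Si](C)(C)C | intermediate
10 | 1,1-dimethoxyethane (acetaldehyde dimethyl acetal) | CC(OC)OC | starting material
11 | 2-(3-chloropropyl)-4-(1-methoxyethyl)-2-methyl-3-vinylpentanedial (C2 and C3 as in 8, mixture at the two new centres) | O=C[C@@](C)(CCCCl)[C@H](C=C)C(C=O)C(C)OC | intermediate (not isolated)
12 | (2S,3S,4E)-2-(3-chloropropyl)-4-ethylidene-2-methyl-3-vinylpentanedial | O=C[C@@](C)(CCCCl)[C@H](C=C)/C(C=O)=C\C | intermediate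
13 | Meldrum's acid (2,2-dimethyl-1,3-dioxane-4,6-dione) | CC1(C)OC(=O)CC(=O)O1 | starting material
14 | alkylidene Meldrum's acid formed from 12 at its neopentyl aldehyde (stereocentres and enal unchanged) | CC1(C)OC(=O)C(=C[C@@](C)(CCCCl)[C@H](C=C)/C(C=O)=C\C)C(=O)O1 | intermediate (not isolated)
15 | 5-[(1R,5S,6R)-6-(3-chloropropyl)-4-formyl-6-methyl-5-vinylcyclohex-3-en-1-yl]-2,2-dimethyl-1,3-dioxane-4,6-dione | C[C@@]1(CCCCl)[C@@H](C2C(=O)OC(C)(C)OC2=O)CC=C(C=O)[C@H]1C=C | intermediate
16 | spiro-Meldrum's acid trans-decalin enal (C4 spiro centre, C7=C8–CHO, 9-vinyl, 10-methyl; H-5 and H-9 on the face opposite to CH3-10) | C[C@@]12CCCC3(C(=O)OC(C)(C)OC3=O)[C@H]1CC=C(C=O)[C@H]2C=C | intermediate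
17 | C8 epimer of 18 (axial formyl group) | C[C@@]12CCCC3(C(=O)OC(C)(C)OC3=O)[C@H]1CC[C@@H](C=O)[C@H]2C=C | intermediate (not isolated)
18 | saturated (8S)-aldehyde (equatorial CHO trans to the 9-vinyl group) | C[C@@]12CCCC3(C(=O)OC(C)(C)OC3=O)[C@H]1CC[C@H](C=O)[C@H]2C=C | intermediate
19 | 1,3-dioxolane acetal of 18 | C[C@@]12CCCC3(C(=O)OC(C)(C)OC3=O)[C@H]1CC[C@H](C4OCCO4)[C@H]2C=C | intermediate
20 | 4,4-bis(hydroxymethyl)-8-(1,3-dioxolan-2-yl)-9-vinyl trans-decalin (labdane numbering) | C[C@@]12CCCC(CO)(CO)[C@H]1CC[C@H](C3OCCO3)[C@H]2C=C | intermediate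
21 | 3-bromofuran-2(5H)-one | O=C1OCC=C1Br | starting material
22 | B-alkyl-9-BBN borane from 20 (boron on C12) | C[C@@]12CCCC(CO)(CO)[C@H]1CC[C@H](C3OCCO3)[C@H]2CCB3C4CCCC3CCC4 | intermediate (not isolated)
23 | dioxolane-protected target | C[C@@]12CCCC(CO)(CO)[C@H]1CC[C@H](C3OCCO3)[C@H]2CCC1=CCOC1=O | intermediate
24 | 3-{2-[(1R,2S,4aS,8aS)-2-formyl-5,5-bis(hydroxymethyl)-8a-methyldecahydronaphthalen-1-yl]ethyl}furan-2(5H)-one | C[C@@]12CCCC(CO)(CO)[C@H]1CC[C@H](C=O)[C@H]2CCC1=CCOC1=O | target

Total step count: 14. Longest linear sequence: 14 steps (from 1).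

Steps most likely to fail

Step 8 (key step). Meldrum's acid may condense with, or add in conjugate fashion to, the enal instead of the neopentyl aldehyde. The dienamine may form sluggishly from the hindered α-branched enal, or may close onto the free aldehyde in a vinylogous aldol before condensation. Facial selectivity at C5 may also be eroded. Fallback, setting out from 12: the enal is masked and activated as the tert-butyldimethylsilyl dienol ether F1 (TBSCl, NaI, Et3N, MeCN), which cannot condense with Meldrum's acid. Knoevenagel condensation at the remaining aldehyde (piperidinium acetate, CH2Cl2) should give the isolable silyl dienol ether alkylidene Meldrum's acid F2. A Lewis acid (Sc(OTf)3, CH2Cl2, −40 °C) then triggers an intramolecular vinylogous Mukaiyama–Michael addition, and aqueous work-up returns to the route at 15.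

Step 7. The enol silane of the 1,5-dialdehyde may close onto the second formyl group as a silylated lactol, the hindered enol silane may add slowly to the oxocarbenium ion, or elimination of methanol may be incomplete. Fallback, setting out from 7: oxidative lactonisation at the less hindered carbinol (PhI(OAc)2, TEMPO) should give the regioisomeric lactone F3, whose lithium enolate (LiN(iPr)2, THF, −78 °C) adds to acetaldehyde to give the aldol lactone F4. Mesylation and elimination (MsCl, Et3N; then DBU) give the α-ethylidene lactone F5, i-Bu2AlH reduces it to the allylic neopentyl diol F6, and Swern oxidation returns to the route at 12.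

Step 13. The base-sensitive bromobutenolide may decompose, or the hindered alkylborane may undergo protodeboronation or β-hydride elimination faster than transmetalation. Fallback, setting out from 20: the diol is protected as the acetonide F7 (2,2-dimethoxypropane, pyridinium p-toluenesulfonate). Hydroboration–oxidation (9-BBN; NaBO3·4H2O) gives the primary alcohol F8 and Dess–Martin oxidation the aldehyde F9. Horner–Wadsworth–Emmons olefination with diethyl (2-oxotetrahydrofuran-3-yl)phosphonate (NaH, THF) gives the α-alkylidene butyrolactone F10. RhCl3·3H2O in hot ethanol moves the exocyclic double bond into the ring to give the protected butenolide F11. Aqueous HCl in THF removes both acetals and returns to the route at 24.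

Further compounds
F1 | step 8 | tert-butyldimethylsilyl dienol ether of 12 | O=C[C@@](C)(CCCCl)[C@H](C=C)C(C=C)=CO[Si](C)(C)C(C)(C)C
F2 | step 8 | silyl dienol ether alkylidene Meldrum's acid | CC1(C)OC(=O)C(=C[C@@](C)(CCCCl)[C@H](C=C)C(C=C)=CO[Si](C)(C)C(C)(C)C)C(=O)O1
F3 | step 7 | 5-(3-chloropropyl)-5-methyl-4-vinyltetrahydro-2H-pyran-2-one (stereocentres as in 7) | O=C1C[C@@H](C=C)[C@](C)(CCCCl)CO1
F4 | step 7 | 3-(1-hydroxyethyl) aldol lactone | O=C1C(C(C)O)[C@@H](C=C)[C@](C)(CCCCl)CO1
F5 | step 7 | (E)-3-ethylidene lactone | O=C1/C(=C/C)[C@@H](C=C)[C@](C)(CCCCl)CO1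
F6 | step 7 | 2-(3-chloropropyl)-4-ethylidene-2-methyl-3-vinylpentane-1,5-diol | OC/C(=C/C)[C@@H](C=C)[C@](C)(CCCCl)CO
F7 | step 13 | acetonide of 20 | C[C@@]12CCCC3(COC(C)(C)OC3)[C@H]1CC[C@H](C4OCCO4)[C@H]2C=C
F8 | step 13 | C12 primary alcohol | C[C@@]12CCCC3(COC(C)(C)OC3)[C@H]1CC[C@H](C4OCCO4)[C@H]2CCO
F9 | step 13 | C12 aldehyde | C[C@@]12CCCC3(COC(C)(C)OC3)[C@H]1CC[C@H](C4OCCO4)[C@H]2CC=O
F10 | step 13 | (E)-α-alkylidene butyrolactone | C[C@@]12CCCC3(COC(C)(C)OC3)[C@H]1CC[C@H](C4OCCO4)[C@H]2C/C=C1\CCOC1=O
F11 | step 13 | doubly acetal-protected butenolide | C[C@@]12CCCC3(COC(C)(C)OC3)[C@H]1CC[C@H](C4OCCO4)[C@H]2CCC1=CCOC1=O
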